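**Retrosynthetic overview**
1. Feature: in the 6-bromoindole, C6–Br is para to C3a. The benzo ring is therefore a 4-bromophenyl group bonded through C3a to C3, and either of its two equivalent ortho carbons can become C7a.
2. Last skeletal bond: N1–C7a, made by oxidative aryl C–H amination of an N-tosyl 2-(4-bromophenyl)enamine. Its future C3 already carries the complete imidazolyl maleimide.
3. Indole C2 comes from a formamide acetal condensed on the benzylic CH2 of a 3-(4-bromobenzyl)maleimide, and N1 comes from p-toluenesulfonamide.
4. The benzyl maleimide comes from 2,3-dibromo-N-methylmaleimide by two successive cross-couplings, first with a benzylzinc and then with a 5-stannylimidazole.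
5. Ring order: the benzene, imidazole and imide rings are bought. The pyrrole ring of the indole is the only new ring (step 6). The imide ring is then opened and reclosed (N–Me to O to N–H), with loss of tosyl.

Key step: step 6

Remark: the imide is carried as N-methyl because a formamide acetal methylates a free imide N–H and that N–H would rival the sulfonamide as a ligand for palladium. It is exchanged for N–H through the anhydride at the end.
Remark: the benzyl maleimide is not made from an arylpyruvate ester and an acetamide. The alkoxide base of that condensation turns the arylpyruvate wholly into its unreactive enolate.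
Remark: 7, 8 and 10 are drawn as E isomers (heteroatom cis to the aryl group). These push–pull alkenes interconvert with their Z forms, and 8 stands for the enol/aldehyde tautomer set. Compounds 1, 2 (THF solution), 4, 6 and 9 are catalogue items.

**Step 1**
Reactants: 1 3,4-dibromo-1-methyl-1H-pyrrole-2,5-dione; 2 4-bromobenzylzinc bromide
Product: 3 3-bromo-4-(4-bromobenzyl)-1-methyl-1H-pyrrole-2,5-dione
Conditions: Pd(PPh3)4 (3 mol %), 1 (1.5 equiv), slow addition of 2 (1.0 equiv, 0.5 M in THF), THF, 0 °C to rt
Reagents that add atoms: none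
Why: In this Negishi coupling the electron-poor vinylic C–Br bonds of 1 add to zerovalent palladium far faster than the aryl C–Br bond, and excess 1 with slow addition of 2 should hold the reaction at monosubstitution because 3 is the less reactive halide.

**Step 2**
Reactants: 3 3-bromo-4-(4-bromobenzyl)-1-methyl-1H-pyrrole-2,5-dione; 4 1-methyl-5-(tributylstannyl)-1H-imidazole
Product: 5 3-(4-bromobenzyl)-1-methyl-4-(1-methyl-1H-imidazol-5-yl)-1H-pyrrole-2,5-dione
Conditions: Pd2(dba)3 (2.5 mol %), AsPh3 (10 mol %), CuI (10 mol %), 1,4-dioxane, 60 °C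
Reagents that add atoms: none
Why: In this Stille coupling zerovalent palladium inserts into the vinylogous acyl C–Br bond of 3 well below the temperature at which the bromoarene reacts, AsPh3 and CuI speed transmetalation from tin, and the base-free medium leaves the acidic benzylic CH2 alone.

**Step 3**
Reactants: 5 3-(4-bromobenzyl)-1-methyl-4-(1-methyl-1H-imidazol-5-yl)-1H-pyrrole-2,5-dione; 6 N,N-dimethylformamide dimethyl acetal
Product: 7 3-[(E)-1-(4-bromophenyl)-2-(dimethylamino)ethenyl]-1-methyl-4-(1-methyl-1H-imidazol-5-yl)-1H-pyrrole-2,5-dione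
Conditions: 6 (4 equiv), DMF, 90 °C, methanol allowed to distil off
Reagents that add atoms: none
Why: This is a formamide acetal condensation on a vinylogous CH-acid (the reaction type of the first stage of the Leimgruber–Batcho synthesis), in which the CH2, benzylic and γ to the C5 carbonyl through C3=C4, is deprotonated by methoxide from 6 and the extended enolate attacks the methoxyiminium ion at its γ carbon, with loss of methanol fixing the push–pull dienamine.

**Step 4**
Reactants: 7 3-[(E)-1-(4-bromophenyl)-2-(dimethylamino)ethenyl]-1-methyl-4-(1-methyl-1H-imidazol-5-yl)-1H-pyrrole-2,5-dione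
Product: 8 3-[(E)-1-(4-bromophenyl)-2-hydroxyethenyl]-1-methyl-4-(1-methyl-1H-imidazol-5-yl)-1H-pyrrole-2,5-dione (enol of the α-formyl compound)
Conditions: 1 M aq HCl, THF, 40 °C; then brought to pH 7
Reagents that add atoms: water, O
Why: In this acid hydrolysis of a push–pull enamine, protonation at the aryl-bearing carbon gives an iminium ion, water adds, dimethylamine leaves as its salt and the formyl compound settles as the conjugated enol, while imide, imidazole and aryl bromide are inert to dilute acid.

**Step 5**
Reactants: 8 3-[(E)-1-(4-bromophenyl)-2-hydroxyethenyl]-1-methyl-4-(1-methyl-1H-imidazol-5-yl)-1H-pyrrole-2,5-dione; 9 p-toluenesulfonamide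
Product: 10 N-{(E)-2-(4-bromophenyl)-2-[1-methyl-4-(1-methyl-1H-imidazol-5-yl)-2,5-dioxo-2,5-dihydro-1H-pyrrol-3-yl]ethenyl}-4-methylbenzenesulfonamide
Conditions: 9 (1.5 equiv), TsOH·H2O (1.2 equiv), toluene, Dean–Stark, reflux
Reagents that add atoms: none
Why: This is the acid-catalysed dehydrative condensation of a sulfonamide with an α-aryl formyl compound, the usual way to N-tosyl 2-aryl enamines, in which the first equivalent of acid is taken up by imidazole N3, the rest activates the aldehyde tautomer, and removal of water with tautomerisation of the N-sulfonyl imine into conjugation drives the equilibrium.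

**Step 6**
Reactants: 10 N-{(E)-2-(4-bromophenyl)-2-[1-methyl-4-(1-methyl-1H-imidazol-5-yl)-2,5-dioxo-2,5-dihydro-1H-pyrrol-3-yl]ethenyl}-4-methylbenzenesulfonamide
Product: 11 3-[6-bromo-1-(4-methylbenzenesulfonyl)-1H-indol-3-yl]-1-methyl-4-(1-methyl-1H-imidazol-5-yl)-1H-pyrrole-2,5-dione
Conditions: Pd(OAc)2 (10 mol %), Cu(OAc)2 (3 equiv), DMSO, 100 °C, N2
Reagents that add atoms: none
Why: Acetate removes the acidic sulfonamide proton and divalent palladium binds nitrogen; in the E isomer concerted metalation–deprotonation of an ortho C–H bond gives a six-membered azapalladacycle (Pd, N1, C2, C3, C3a, C7a), and C–N reductive elimination forms N1–C7a before Cu(OAc)2 returns zerovalent palladium to the divalent state. The closest known reaction type is the Pd(OAc)2/Cu(OAc)2 oxidative C–H amination of N-sulfonyl 2-aryl enamines that carry an acceptor at the future C3, a relative of the carbazole synthesis from 2-amidobiaryls. The one ring closed is the five-membered pyrrole ring of the indole, formed by contraction of the palladacycle on reductive elimination and delivered directly at the aromatic oxidation level, and no stereocentre is created. Regioselectivity needs no control, because the two ortho C–H bonds of the 4-bromophenyl ring are related by symmetry and either one places bromine at C6. Selectivity for C–H over C–Br rests on the phosphine-free medium, where the excess of divalent copper should reoxidise zerovalent palladium before it inserts into the bromoarene, while the third equivalent of Cu(OAc)2 occupies imidazole N3 and the N-methyl group removes the imide N–H as a rival ligand. The Z isomer is fed into the reactive E form by rotation about the polarised C=C bond and through the N-sulfonyl imine tautomer.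

**Step 7**
Reactants: 11 3-[6-bromo-1-(4-methylbenzenesulfonyl)-1H-indol-3-yl]-1-methyl-4-(1-methyl-1H-imidazol-5-yl)-1H-pyrrole-2,5-dione
Product: 13 3-(6-bromo-1H-indol-3-yl)-4-(1-methyl-1H-imidazol-5-yl)furan-2,5-dione, via dipotassium maleate salt 12 (not isolated)
Conditions: KOH (10 equiv), EtOH–H2O, reflux; then 2 M HCl to pH 2, then pH 5 and extraction
Reagents that add atoms: potassium hydroxide, [K+].[OH-]
Why: In this alkaline hydrolysis, as practised on N-methyl diarylmaleimides, hydroxide cleaves the activated indole N-sulfonyl bond and opens the imide to the maleate with loss of methylamine, and on acidification the cis-diacid on a tetrasubstituted alkene closes by itself to the anhydride, with bromoarene and N-methylimidazole untouched.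

**Step 8**
Reactants: 13 3-(6-bromo-1H-indol-3-yl)-4-(1-methyl-1H-imidazol-5-yl)furan-2,5-dione
Product: 14 didemnimide D, 3-(6-bromo-1H-indol-3-yl)-4-(1-methyl-1H-imidazol-5-yl)-1H-pyrrole-2,5-dione
Conditions: (Me3Si)2NH (10 equiv), MeOH (5 equiv), DMF, rt to 60 °C
Reagents that add atoms: hexamethyldisilazane, C[Si](C)(C)N[Si](C)(C)C
Why: In this anhydride-to-imide exchange methanol releases ammonia slowly from the disilazane, ammonia is acylated at either carbonyl, and silylation-assisted dehydration recloses the five-membered ring as the N–H imide under near-neutral conditions that touch no other group.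

**Compound list**
1 | 3,4-dibromo-1-methyl-1H-pyrrole-2,5-dione | CN1C(=O)C(Br)=C(Br)C1=O | starting material
2 | 4-bromobenzylzinc bromide | Br[Zn]Cc1ccc(Br)cc1 | starting material
3 | 3-bromo-4-(4-bromobenzyl)-1-methyl-1H-pyrrole-2,5-dione | CN1C(=O)C(Br)=C(Cc2ccc(Br)cc2)C1=O | intermediate
4 | 1-methyl-5-(tributylstannyl)-1H-imidazole | CCCC[Sn](CCCC)(CCCC)c1cncn1C | starting material
5 | 3-(4-bromobenzyl)-1-methyl-4-(1-methyl-1H-imidazol-5-yl)-1H-pyrrole-2,5-dione | CN1C(=O)C(Cc2ccc(Br)cc2)=C(c2cncn2C)C1=O | intermediate
6 | N,N-dimethylformamide dimethyl acetal | COC(OC)N(C)C | starting material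
7 | 3-[(E)-1-(4-bromophenyl)-2-(dimethylamino)ethenyl]-1-methyl-4-(1-methyl-1H-imidazol-5-yl)-1H-pyrrole-2,5-dione | CN(C)/C=C(\c1ccc(Br)cc1)C1=C(c2cncn2C)C(=O)N(C)C1=O | intermediate
8 | 3-[(E)-1-(4-bromophenyl)-2-hydroxyethenyl]-1-methyl-4-(1-methyl-1H-imidazol-5-yl)-1H-pyrrole-2,5-dione | O/C=C(\c1ccc(Br)cc1)C1=C(c2cncn2C)C(=O)N(C)C1=O | intermediate
9 | p-toluenesulfonamide | Cc1ccc(S(N)(=O)=O)cc1 | starting material
10 | N-{(E)-2-(4-bromophenyl)-2-[1-methyl-4-(1-methyl-1H-imidazol-5-yl)-2,5-dioxo-2,5-dihydro-1H-pyrrol-3-yl]ethenyl}-4-methylbenzenesulfonamide | Cc1ccc(S(=O)(=O)N/C=C(\c2ccc(Br)cc2)C2=C(c3cncn3C)C(=O)N(C)C2=O)cc1 | intermediate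
11 | 3-[6-bromo-1-(4-methylbenzenesulfonyl)-1H-indol-3-yl]-1-methyl-4-(1-methyl-1H-imidazol-5-yl)-1H-pyrrole-2,5-dione | Cn1cncc1C1=C(c2cn(S(=O)(=O)c3ccc(C)cc3)c3cc(Br)ccc23)C(=O)N(C)C1=O | intermediate
12 | dipotassium (Z)-2-(6-bromo-1H-indol-3-yl)-3-(1-methyl-1H-imidazol-5-yl)but-2-enedioate | [K+].[K+].[O-]C(=O)/C(c1cncn1C)=C(c1c[nH]c2cc(Br)ccc12)\C(=O)[O-] | intermediate
13 | 3-(6-bromo-1H-indol-3-yl)-4-(1-methyl-1H-imidazol-5-yl)furan-2,5-dione | Cn1cncc1C1=C(c2c[nH]c3cc(Br)ccc23)C(=O)OC1=O | intermediate
14 | didemnimide D | Cn1cncc1C1=C(c2c[nH]c3cc(Br)ccc23)C(=O)NC1=O | target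

Total step count: 8
Longest linear sequence: 8 steps (1 to 14)

**Steps most likely to fail**

1. Step 6.
- Risk: binding of imidazole N3 of substrate and product to palladium may stall turnover, and C–H palladation of the twisted, mildly deactivated aryl ring may be slow.
- Risk: at the temperature needed, three processes may compete. One is thermal six-electron ring closure of the enamine C=C, maleimide C3=C4 and imidazole C5=C4 triene with loss of the sulfonamide. The others are oxidative dimerisation at imidazole C2–H and insertion of transient zerovalent palladium into C–Br.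
- Fallback: it sets out from 1 and 4 and comes back at 11, taking the indole ring ready-made. 6-Bromoindole (2 equiv) and EtMgBr in THF give (6-bromo-1H-indol-1-yl)magnesium bromide F1. This attacks 1 through its C3 by addition–elimination to give 3-bromo-4-(6-bromo-1H-indol-3-yl)-1-methyl-1H-pyrrole-2,5-dione F2. NaH and TsCl in THF give 3-bromo-4-[6-bromo-1-(4-methylbenzenesulfonyl)-1H-indol-3-yl]-1-methyl-1H-pyrrole-2,5-dione F3, whose N-sulfonyl group restores the reactivity of the vinylic C–Br bond. Stille coupling of F3 with 4 under the conditions of step 2 gives 11.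

2. Step 3.
- Risk: deprotonation and condensation at the hindered CH2 may be slow.
- Risk: the ring alkene may drift to the exocyclic benzylidene position.
- Risk: on prolonged heating the new dienamine may close onto imidazole C4 with loss of dimethylamine.
- Fallback: it sets out from 1 and comes back at 8. The formyl carbon arrives with the aryl group, so no vinylogous deprotonation is needed. 4-Bromophenylacetaldehyde and morpholine (toluene, Dean–Stark) give 4-[(E)-2-(4-bromophenyl)ethenyl]morpholine F4. In a Stork enamine-type addition–elimination (Et3N, CH2Cl2, 0 °C to rt) its aryl-bearing carbon displaces one bromide of 1 to give 3-bromo-4-[(E)-1-(4-bromophenyl)-2-(morpholin-4-yl)ethenyl]-1-methyl-1H-pyrrole-2,5-dione F5. Stille coupling with 4 as in step 2 gives 3-[(E)-1-(4-bromophenyl)-2-(morpholin-4-yl)ethenyl]-1-methyl-4-(1-methyl-1H-imidazol-5-yl)-1H-pyrrole-2,5-dione F6. Hydrolysis of F6 as in step 4 gives 8.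

3. Step 5.
- Risk: the weakly nucleophilic sulfonamide may not overcome an unfavourable condensation equilibrium with the stabilised enol.
- Risk: long heating in acid may cause deformylation back to 5.
- Fallback: it sets out from 8 and comes back at 10, replacing acid-catalysed condensation by anionic vinylic substitution. TsCl and Et3N (CH2Cl2, 0 °C) convert 8 into (E)-2-(4-bromophenyl)-2-[1-methyl-4-(1-methyl-1H-imidazol-5-yl)-2,5-dioxo-2,5-dihydro-1H-pyrrol-3-yl]ethenyl 4-methylbenzenesulfonate F7. The potassium salt of 9 (K2CO3, MeCN, rt) adds to the terminal carbon of this doubly vinylogous acyl system and expels tosylate, giving 10 after mild acidification.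

**Further compounds**
F1 | step 6 | (6-bromo-1H-indol-1-yl)magnesium bromide | Br[Mg]n1ccc2ccc(Br)cc21
F2 | step 6 | 3-bromo-4-(6-bromo-1H-indol-3-yl)-1-methyl-1H-pyrrole-2,5-dione | CN1C(=O)C(Br)=C(c2c[nH]c3cc(Br)ccc23)C1=O
F3 | step 6 | 3-bromo-4-[6-bromo-1-(4-methylbenzenesulfonyl)-1H-indol-3-yl]-1-methyl-1H-pyrrole-2,5-dione | CN1C(=O)C(Br)=C(c2cn(S(=O)(=O)c3ccc(C)cc3)c3cc(Br)ccc23)C1=O
F4 | step 3 | 4-[(E)-2-(4-bromophenyl)ethenyl]morpholine | Brc1ccc(/C=C/N2CCOCC2)cc1
F5 | step 3 | 3-bromo-4-[(E)-1-(4-bromophenyl)-2-(morpholin-4-yl)ethenyl]-1-methyl-1H-pyrrole-2,5-dione | C1COCCN1/C=C(\c1ccc(Br)cc1)C1=C(Br)C(=O)N(C)C1=O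
F6 | step 3 | 3-[(E)-1-(4-bromophenyl)-2-(morpholin-4-yl)ethenyl]-1-methyl-4-(1-methyl-1H-imidazol-5-yl)-1H-pyrrole-2,5-dione | C1COCCN1/C=C(\c1ccc(Br)cc1)C1=C(c2cncn2C)C(=O)N(C)C1=O
F7 | step 5 | (E)-2-(4-bromophenyl)-2-[1-methyl-4-(1-methyl-1H-imidazol-5-yl)-2,5-dioxo-2,5-dihydro-1H-pyrrol-3-yl]ethenyl 4-methylbenzenesulfonate | Cc1ccc(S(=O)(=O)O/C=C(\c2ccc(Br)cc2)C2=C(c3cncn3C)C(=O)N(C)C2=O)cc1
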